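Ring D (dihydropyran: O1′ on C10, quaternary C2′, carbinol C3′, C4′H2 on C11) is cut at C11–C4′ and O1′–C2′. The C10=C11 enol ether shared by rings C and D is the enol of a dibenzo[b,f]oxepin-10(11H)-one, whose C11/O10 pair is a 1,3-C,O-dinucleophile. In one flask the ketone enolate is C-alkylated by the iodide of (2S,3R)-2,3-epoxynerol and the C10 oxygen then opens the epoxide 6-endo at its tertiary carbon with inversion, so both stereocentres of ring D derive from one Sharpless epoxidation. The protected ketone comes from a palladium-catalysed α-arylation joining rings A and B and a fluoride-triggered SNAr closure of ring C.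

Key step: step 9

Locants: dibenzo[b,f]oxepine numbering; ring A = benzo ring C1–C4 (prenyl at C2, oxygen at C3), ring B = benzo ring C6–C9 (oxygen at C7), ring C = oxepine, ring D = dihydropyran (primed locants).
Remark on the chemistry: acid-catalysed opening of the trisubstituted epoxide at its tertiary carbon by the tethered oxygen is taken to be stereospecific (anti, with inversion).

Step 1
Reactants: 1 nerol, (2Z)-3,7-dimethylocta-2,6-dien-1-ol
Product: 2 (2S,3R)-2,3-epoxynerol, [(2S,3R)-3-methyl-3-(4-methylpent-3-en-1-yl)oxiran-2-yl]methanol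
Conditions: Ti(OiPr)4 (5 mol%), L-(+)-diethyl tartrate (6 mol%), t-BuOOH, 4 Å molecular sieves, CH2Cl2, −20 °C
Reagents that add atoms: tert-butyl hydroperoxide, CC(C)(C)OO
Why: Sharpless asymmetric epoxidation, in which the titanium tartrate complex binds the allylic alcohol and delivers oxygen to one face of the 2,3-olefin only (the isolated 6,7-olefin does not react), L-(+)-tartrate giving the 2S epoxide while the Z geometry of nerol fixes the quaternary carbon as 3R.

Step 2
Reactants: 2 (2S,3R)-2,3-epoxynerol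
Product: 3 (2R,3R)-3-(iodomethyl)-2-methyl-2-(4-methylpent-3-en-1-yl)oxirane (the iodide of 2)
Conditions: PPh3, imidazole, I2, CH2Cl2, 0 °C
Reagents that add atoms: iodine, II
Why: Appel-type iodination, in which the primary hydroxyl is activated as an alkoxyphosphonium ion and displaced by iodide at C1 under imidazole buffering, so the epoxide and both stereocentres are untouched (the CH descriptor changes from S to R only because iodine changes the priority order).

Step 3
Reactants: 4 1-(2-fluoro-4-hydroxyphenyl)ethan-1-one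
Product: 5 1-[2-fluoro-4-{[2-(trimethylsilyl)ethoxy]methoxy}phenyl]ethan-1-one
Conditions: SEMCl, i-Pr2NEt, CH2Cl2, 0 °C → rt
Reagents that add atoms: 2-(trimethylsilyl)ethoxymethyl chloride, C[Si](C)(C)CCOCCl
Why: Williamson-type O-alkylation of the acidic phenol, giving an SEM acetal that should survive phosphate base, palladium catalysis and caesium fluoride at moderate temperature and is cleaved by fluoride only on heating.

Step 4
Reactants: 6 4,6-dibromobenzene-1,3-diol
Product: 7 1,5-dibromo-2,4-bis[(tert-butyldimethylsilyl)oxy]benzene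
Conditions: TBSCl, imidazole, DMF, rt
Reagents that add atoms: tert-butyldimethylsilyl chloride, CC(C)(C)[Si](C)(C)Cl
Why: Imidazole-promoted silylation of both phenols, giving ethers that tolerate the arylmagnesium and palladium steps and later serve as the fluoride-labile trigger for ring closure.

Step 5
Reactants: 7 1,5-dibromo-2,4-bis[(tert-butyldimethylsilyl)oxy]benzene
Product: 9 1-bromo-2,4-bis[(tert-butyldimethylsilyl)oxy]-5-(3-methylbut-2-en-1-yl)benzene, via arylmagnesium chloride 8 (not isolated)
Conditions: i-PrMgCl·LiCl (1.05 equiv), THF, 0 °C → rt; then CuI (5 mol%), prenyl bromide, −20 → 0 °C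
Reagents that add atoms: prenyl bromide (1-bromo-3-methylbut-2-ene), CC(C)=CCBr
Why: Bromine–magnesium exchange (the two bromides are equivalent by symmetry and the electron-rich arylmagnesium formed should not exchange again) followed by copper-catalysed allylic substitution at the unhindered primary carbon of prenyl bromide (SN2, not SN2′), which gives the linear prenyl group.

Step 6
Reactants: 5 1-[2-fluoro-4-{[2-(trimethylsilyl)ethoxy]methoxy}phenyl]ethan-1-one and 9 1-bromo-2,4-bis[(tert-butyldimethylsilyl)oxy]-5-(3-methylbut-2-en-1-yl)benzene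
Product: 10 2-{2,4-bis[(tert-butyldimethylsilyl)oxy]-5-(3-methylbut-2-en-1-yl)phenyl}-1-[2-fluoro-4-{[2-(trimethylsilyl)ethoxy]methoxy}phenyl]ethan-1-one
Conditions: Pd(OAc)2 (3 mol%), XPhos (6 mol%), K3PO4, toluene, 90 °C
Reagents that add atoms: none
Why: Palladium-catalysed ketone α-arylation (oxidative addition of the aryl bromide to zerovalent palladium, phosphate-mediated formation of the palladium enolate of the methyl ketone, reductive elimination), in which the bulky biarylphosphine should enforce monoarylation while the C–F bond and the silyl ethers stay inert.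

Step 7
Reactants: 10 the deoxybenzoin of step 6
Product: 12 3-hydroxy-2-(3-methylbut-2-en-1-yl)-7-{[2-(trimethylsilyl)ethoxy]methoxy}dibenzo[b,f]oxepin-10(11H)-one, via fluoro diphenol 11 (not isolated)
Conditions: CsF (3 equiv), DMF (0.02 M), rt then 70 °C
Reagents that add atoms: none
Why: Fluoride removes both aryl silyl groups and the phenoxide ortho to the benzylic CH2 displaces the fluoride ortho to the ketone in an intramolecular SNAr reaction (Meisenheimer intermediate stabilised by the carbonyl), closing oxepine ring C, while the other phenoxide cannot reach the C–F carbon and dilution suppresses intermolecular etherification.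

Step 8
Reactants: 12 3-hydroxy-2-(3-methylbut-2-en-1-yl)-7-{[2-(trimethylsilyl)ethoxy]methoxy}dibenzo[b,f]oxepin-10(11H)-one
Product: 13 3-[(tert-butyldimethylsilyl)oxy]-2-(3-methylbut-2-en-1-yl)-7-{[2-(trimethylsilyl)ethoxy]methoxy}dibenzo[b,f]oxepin-10(11H)-one
Conditions: TBSCl, imidazole, DMF, rt
Reagents that add atoms: tert-butyldimethylsilyl chloride, CC(C)(C)[Si](C)(C)Cl
Why: Silylation of the free phenol, so that the C11 enolate is the only nucleophile in the next step.

Step 9
Reactants: 13 the silyl- and SEM-protected dibenzo[b,f]oxepin-10(11H)-one and 3 the epoxy iodide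
Product: 15 the 3-O-TBS 7-O-SEM ether of the target (ring D complete with free 3′-OH and 2′S,3′S configuration), via epoxy ketone 14 (not isolated)
Conditions: t-BuOK (1.0 equiv), THF, −78 °C; 3 (1.1 equiv), −78 → 0 °C; then CH2Cl2, (1S)-(+)-10-camphorsulfonic acid (0.3 equiv), 0 °C → rt
Reagents that add atoms: none
Why: Deprotonation at C11 gives the potassium enolate, whose α-carbon displaces the primary iodide of 3 (SN2) to give epoxy ketone 14, and on acidification the C10 carbonyl (enol) oxygen attacks the protonated epoxide at its tertiary carbon and loss of H-11 gives the conjugated enol ether, so that C11–C4′ and O1′–C2′ are both formed in one flask. The closest known reactions are enolate alkylation with 2,3-epoxyalkyl halides and the acid-catalysed conversion of ortho-(epoxyprenyl)phenols and 2-(epoxyprenyl)-1,3-dicarbonyl compounds into 3-hydroxy-2,2-dialkyl dihydropyrans. Ring D closes in a 6-endo-tet mode. C3′ keeps the configuration installed by the Sharpless epoxidation because its C–O bond is never broken, and C2′ is set by backside attack with inversion at the tertiary carbon, which places the 3′-OH trans to the 2′-methyl group. The step needs C- over O-alkylation and monoalkylation (soft iodide, potassium enolate in THF without polar additive, steric bulk of the first substituent) and 6-endo over 5-exo opening (acid catalysis directs attack to the tertiary carbon, which best supports positive charge). The strained bicyclic ketal that could form by addition of the new hydroxyl to C10 is a reversible side channel that should drain to the enol ether conjugated with rings A and B.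

Step 10
Reactants: 15 the 3-O-TBS 7-O-SEM ether of the target
Product: 16 the target, CNP0185870.1
Conditions: TBAF (6 equiv), ethylenediamine (3 equiv), DMF, 70 °C, under argon
Reagents that add atoms: none
Why: Fluoride cleaves the aryl silyl ether at once and on heating attacks the trimethylsilyl group of the SEM acetal, which fragments to ethene, formaldehyde (trapped by ethylenediamine) and the phenoxide, while the enol ether, the olefins and both stereocentres are inert to these basic conditions.

Compound list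
1 | nerol, (2Z)-3,7-dimethylocta-2,6-dien-1-ol | CC(C)=CCC/C(C)=C\CO | starting material
2 | (2S,3R)-2,3-epoxynerol, [(2S,3R)-3-methyl-3-(4-methylpent-3-en-1-yl)oxiran-2-yl]methanol | OC[C@@H]1O[C@]1(C)CCC=C(C)C | intermediate
3 | (2R,3R)-3-(iodomethyl)-2-methyl-2-(4-methylpent-3-en-1-yl)oxirane | IC[C@@H]1O[C@]1(C)CCC=C(C)C | intermediate
4 | 1-(2-fluoro-4-hydroxyphenyl)ethan-1-one | CC(=O)c1ccc(O)cc1F | starting material
5 | 1-[2-fluoro-4-{[2-(trimethylsilyl)ethoxy]methoxy}phenyl]ethan-1-one | CC(=O)c1ccc(OCOCC[Si](C)(C)C)cc1F | intermediate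
6 | 4,6-dibromobenzene-1,3-diol | Oc1cc(O)c(Br)cc1Br | starting material
7 | 1,5-dibromo-2,4-bis[(tert-butyldimethylsilyl)oxy]benzene | CC(C)(C)[Si](C)(C)Oc1cc(O[Si](C)(C)C(C)(C)C)c(Br)cc1Br | intermediate
8 | {5-bromo-2,4-bis[(tert-butyldimethylsilyl)oxy]phenyl}magnesium chloride | Cl[Mg]c1cc(Br)c(O[Si](C)(C)C(C)(C)C)cc1O[Si](C)(C)C(C)(C)C | intermediate (not isolated)
9 | 1-bromo-2,4-bis[(tert-butyldimethylsilyl)oxy]-5-(3-methylbut-2-en-1-yl)benzene | CC(C)=CCc1cc(Br)c(O[Si](C)(C)C(C)(C)C)cc1O[Si](C)(C)C(C)(C)C | intermediate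
10 | 2-{2,4-bis[(tert-butyldimethylsilyl)oxy]-5-(3-methylbut-2-en-1-yl)phenyl}-1-[2-fluoro-4-{[2-(trimethylsilyl)ethoxy]methoxy}phenyl]ethan-1-one | CC(C)=CCc1cc(CC(=O)c2ccc(OCOCC[Si](C)(C)C)cc2F)c(O[Si](C)(C)C(C)(C)C)cc1O[Si](C)(C)C(C)(C)C | intermediate
11 | 2-[2,4-dihydroxy-5-(3-methylbut-2-en-1-yl)phenyl]-1-[2-fluoro-4-{[2-(trimethylsilyl)ethoxy]methoxy}phenyl]ethan-1-one (present as its caesium phenoxide) | CC(C)=CCc1cc(CC(=O)c2ccc(OCOCC[Si](C)(C)C)cc2F)c(O)cc1O | intermediate (not isolated)
12 | 3-hydroxy-2-(3-methylbut-2-en-1-yl)-7-{[2-(trimethylsilyl)ethoxy]methoxy}dibenzo[b,f]oxepin-10(11H)-one | O=C1Cc2cc(CC=C(C)C)c(O)cc2Oc2cc(OCOCC[Si](C)(C)C)ccc21 | intermediate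
13 | 3-[(tert-butyldimethylsilyl)oxy]-2-(3-methylbut-2-en-1-yl)-7-{[2-(trimethylsilyl)ethoxy]methoxy}dibenzo[b,f]oxepin-10(11H)-one | O=C1Cc2cc(CC=C(C)C)c(O[Si](C)(C)C(C)(C)C)cc2Oc2cc(OCOCC[Si](C)(C)C)ccc21 | intermediate
14 | 13 carrying at C11 the [(2S,3R)-3-methyl-3-(4-methylpent-3-en-1-yl)oxiran-2-yl]methyl group (both C11 epimers) | O=C1C(C[C@@H]2O[C@]2(C)CCC=C(C)C)c2cc(CC=C(C)C)c(O[Si](C)(C)C(C)(C)C)cc2Oc2cc(OCOCC[Si](C)(C)C)ccc21 | intermediate (not isolated)
15 | 3-O-tert-butyldimethylsilyl 7-O-[2-(trimethylsilyl)ethoxy]methyl ether of 16, with ring D as in the target (2′S,3′S, free 3′-OH) | CC(C)=CCC[C@]1(C)OC2=C(C[C@@H]1O)c1cc(CC=C(C)C)c(O[Si](C)(C)C(C)(C)C)cc1Oc1cc(OCOCC[Si](C)(C)C)ccc12 | intermediate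
16 | CNP0185870.1: 2-(3-methylbut-2-en-1-yl)dibenzo[b,f]oxepine-3,7-diol fused across C10–C11 to a (2′S,3′S)-3′-hydroxy-2′-methyl-2′-(4-methylpent-3-en-1-yl)-3′,4′-dihydro-2′H-pyran (O1′ on C10, C4′ on C11) | CC(C)=CCC[C@]1(C)OC2=C(C[C@@H]1O)c1cc(CC=C(C)C)c(O)cc1Oc1cc(O)ccc12 | target

Total step count: 10. Longest linear sequence: 7 steps (6 → 7 → 9 → 10 → 12 → 13 → 15 → 16; steps 4 to 10).

Steps most likely to fail

1. Step 9. In the first stage the enolate may be alkylated on oxygen or twice on carbon. In the second stage the epoxide may open 5-exo at the secondary carbon, or the tertiary C–O bond may ionise before attack and erode the configuration at C2′. The fallback makes the tertiary C–O bond first, with water, and closes ring D by forming O1′–C10 instead of O1′–C2′. It sets out from 3 and 13. Acid-catalysed hydrolysis of 3 (dilute HClO4, THF–water, 0 °C; attack at the tertiary carbon with inversion) should give (2R,3S)-1-iodo-3,7-dimethyloct-6-ene-2,3-diol F1. Selective silylation of the secondary hydroxyl (TBSOTf, 2,6-lutidine, −78 °C) should give (2R,3S)-2-[(tert-butyldimethylsilyl)oxy]-1-iodo-3,7-dimethyloct-6-en-3-ol F2. C-alkylation of the potassium enolate of 13 with F2 should give the δ-hydroxy ketone F3. Acid-catalysed cyclodehydration (PPTS, toluene, 4 Å sieves, 60 °C), in which only the tertiary hydroxyl is free to add to C10, should give the 3′-O-silyl ether of 15, F4. Global deprotection of F4 under the conditions of step 10 comes back to the route at 16.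

2. Step 7. At the temperature needed for ring closure fluoride may also attack the SEM group, which frees the ring B phenoxide and shuts down the SNAr reaction, and the second phenoxide may form diaryl ethers between molecules instead of the seven-membered ring. The fallback forms the diaryl ether first and closes ring C by C–C bond formation. It sets out from 5 and 6. SNAr of an excess of 6 with 5 (K2CO3, DMF, 100 °C) should give 1-[2-(2,4-dibromo-5-hydroxyphenoxy)-4-{[2-(trimethylsilyl)ethoxy]methoxy}phenyl]ethan-1-one F5. Silylation (TBSCl, imidazole) should give its tert-butyldimethylsilyl ether F6. Intramolecular palladium-catalysed α-arylation at high dilution (Pd(OAc)2, XPhos, K3PO4, toluene) can only close at the bromide ortho to the aryloxy group and should give 2-bromo-3-[(tert-butyldimethylsilyl)oxy]-7-{[2-(trimethylsilyl)ethoxy]methoxy}dibenzo[b,f]oxepin-10(11H)-one F7. An α-selective Suzuki–Miyaura coupling of F7 with prenylboronic acid pinacol ester comes back to the route at 13.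

3. Step 10. Cleavage of the aryl SEM ether may be slow, and during that time the electron-rich diphenoxide is exposed to heat, to released formaldehyde (hydroxymethylation of the arenes) and to adventitious oxygen. The fallback removes the SEM group at the robust ketone stage so that the last step is a cold desilylation. It sets out from 12. Acidic methanolysis (HCl, MeOH, 40 °C) should give 3,7-dihydroxy-2-(3-methylbut-2-en-1-yl)dibenzo[b,f]oxepin-10(11H)-one F8. Bis-silylation (TBSCl, imidazole, DMF) should give 3,7-bis[(tert-butyldimethylsilyl)oxy]-2-(3-methylbut-2-en-1-yl)dibenzo[b,f]oxepin-10(11H)-one F9. Reaction of F9 with 3 under the conditions of step 9 should give, via the bis-silyl epoxy ketone F10 (not isolated), the 3,7-bis-O-tert-butyldimethylsilyl ether of the target F11. TBAF in THF at 0 °C then comes back to the route at 16.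

Further compounds
F1 | step 9 | (2R,3S)-1-iodo-3,7-dimethyloct-6-ene-2,3-diol | IC[C@H](O)[C@@](C)(O)CCC=C(C)C
F2 | step 9 | (2R,3S)-2-[(tert-butyldimethylsilyl)oxy]-1-iodo-3,7-dimethyloct-6-en-3-ol | IC[C@H](O[Si](C)(C)C(C)(C)C)[C@@](C)(O)CCC=C(C)C
F3 | step 9 | 13 carrying at C11 the (2S,3S)-2-[(tert-butyldimethylsilyl)oxy]-3-hydroxy-3,7-dimethyloct-6-en-1-yl group | O=C1C(C[C@H](O[Si](C)(C)C(C)(C)C)[C@@](C)(O)CCC=C(C)C)c2cc(CC=C(C)C)c(O[Si](C)(C)C(C)(C)C)cc2Oc2cc(OCOCC[Si](C)(C)C)ccc21
F4 | step 9 | 3′-O-tert-butyldimethylsilyl ether of 15 | CC(C)=CCC[C@]1(C)OC2=C(C[C@@H]1O[Si](C)(C)C(C)(C)C)c1cc(CC=C(C)C)c(O[Si](C)(C)C(C)(C)C)cc1Oc1cc(OCOCC[Si](C)(C)C)ccc12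
F5 | step 7 | 1-[2-(2,4-dibromo-5-hydroxyphenoxy)-4-{[2-(trimethylsilyl)ethoxy]methoxy}phenyl]ethan-1-one | CC(=O)c1ccc(OCOCC[Si](C)(C)C)cc1Oc1cc(O)c(Br)cc1Br
F6 | step 7 | 1-[2-{2,4-dibromo-5-[(tert-butyldimethylsilyl)oxy]phenoxy}-4-{[2-(trimethylsilyl)ethoxy]methoxy}phenyl]ethan-1-one | CC(=O)c1ccc(OCOCC[Si](C)(C)C)cc1Oc1cc(O[Si](C)(C)C(C)(C)C)c(Br)cc1Br
F7 | step 7 | 2-bromo-3-[(tert-butyldimethylsilyl)oxy]-7-{[2-(trimethylsilyl)ethoxy]methoxy}dibenzo[b,f]oxepin-10(11H)-one | O=C1Cc2cc(Br)c(O[Si](C)(C)C(C)(C)C)cc2Oc2cc(OCOCC[Si](C)(C)C)ccc21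
F8 | step 10 | 3,7-dihydroxy-2-(3-methylbut-2-en-1-yl)dibenzo[b,f]oxepin-10(11H)-one | O=C1Cc2cc(CC=C(C)C)c(O)cc2Oc2cc(O)ccc21
F9 | step 10 | 3,7-bis[(tert-butyldimethylsilyl)oxy]-2-(3-methylbut-2-en-1-yl)dibenzo[b,f]oxepin-10(11H)-one | O=C1Cc2cc(CC=C(C)C)c(O[Si](C)(C)C(C)(C)C)cc2Oc2cc(O[Si](C)(C)C(C)(C)C)ccc21
F10 | step 10 | F9 carrying at C11 the [(2S,3R)-3-methyl-3-(4-methylpent-3-en-1-yl)oxiran-2-yl]methyl group | O=C1C(C[C@@H]2O[C@]2(C)CCC=C(C)C)c2cc(CC=C(C)C)c(O[Si](C)(C)C(C)(C)C)cc2Oc2cc(O[Si](C)(C)C(C)(C)C)ccc21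
F11 | step 10 | 3,7-bis-O-tert-butyldimethylsilyl ether of 16 | CC(C)=CCC[C@]1(C)OC2=C(C[C@@H]1O)c1cc(CC=C(C)C)c(O[Si](C)(C)C(C)(C)C)cc1Oc1cc(O[Si](C)(C)C(C)(C)C)ccc12
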